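The azecane ring is treated as a seven-membered azepane enlarged by three atoms. In the ring, N1–C2–C3(Me) followed by C4–C5 is a homoallylic amine in disguise, the retron of a [2,3]-sigmatropic shift of an ammonium methylide. The methylide of (S)-1-(3-chloropropyl)-2-[(Z)-prop-1-enyl]azepane, made by fluoride desilylation, forms the C2–C3 bond, breaks the old N–C bond, and delivers the ten-membered ring with the C3 methyl stereocentre by 1,3-chirality transfer, all in one operation. Hydrogenation, N-alkylation of 3,4-bis(6,7-dimethoxyquinolin-5-yl)pyrrole (phenol-directed bromination, double Suzuki coupling) and demethylation complete the route.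

Key step: step 5

Assumption: the two pyrrole–quinoline axes carry no specified configuration in the target, so rotamers about them are treated as one compound.

**Fragment A: the azacycle**

Step 1
Reactants: 1 (S)-1-(tert-butoxycarbonyl)azepane-2-carboxylic acid
Product: 3 tert-butyl (S)-2-formylazepane-1-carboxylate, via N-acylimidazole 2 (not isolated)
Conditions: CDI, CH2Cl2, 0 °C to rt; then i-Bu2AlH, −78 °C; aq. tartaric acid
Reagents that add atoms: none
Why: Staab-type aldehyde synthesis, in which the N-acylimidazole is reduced by i-Bu2AlH to a tetrahedral aluminate that is stable at −78 °C and releases the aldehyde only on work-up, so over-reduction and epimerisation of the α-stereocentre should be avoided.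

Step 2
Reactants: 3 tert-butyl (S)-2-formylazepane-1-carboxylate
Product: 4 tert-butyl (S)-2-[(Z)-prop-1-en-1-yl]azepane-1-carboxylate
Conditions: EtPPh3Br, KN(SiMe3)2, THF, −78 °C to 0 °C
Reagents that add atoms: ethyltriphenylphosphonium bromide, CC[P+](c1ccccc1)(c1ccccc1)c1ccccc1.[Br-]
Why: Wittig olefination with a salt-free non-stabilised ylide is kinetically (Z)-selective through the cis-oxaphosphetane and fast at low temperature, so the α-amino aldehyde should not epimerise; the minor (E)-isomer is to be removed by chromatography because it would erode the later chirality transfer.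

Step 3
Reactants: 4 tert-butyl (S)-2-[(Z)-prop-1-en-1-yl]azepane-1-carboxylate
Product: 5 (S)-2-[(Z)-prop-1-en-1-yl]azepane hydrochloride
Conditions: HCl (4 M in 1,4-dioxane), rt
Reagents that add atoms: hydrogen chloride, Cl
Why: Acidolytic Boc cleavage (loss of 2-methylpropene and CO2) should leave the (Z)-allylic amine untouched and give a non-volatile, storable salt.

Step 4
Reactants: 5 (S)-2-[(Z)-prop-1-en-1-yl]azepane hydrochloride; 6 1-bromo-3-chloropropane
Product: 7 (S)-1-(3-chloropropyl)-2-[(Z)-prop-1-en-1-yl]azepane
Conditions: K2CO3, MeCN, rt to 40 °C (excess 6)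
Reagents that add atoms: none
Why: SN2 N-alkylation in which the bromide end of the dihalide reacts far faster than the chloride end, and the α-branched tertiary amine resists quaternisation, so mono-alkylation is expected.

Step 5
Reactants: 7 (S)-1-(3-chloropropyl)-2-[(Z)-prop-1-en-1-yl]azepane
Product: 10 (3S,4E)-1-(3-chloropropyl)-3-methyl-1,2,3,6,7,8,9,10-octahydroazecine, via silylmethylammonium triflate 8 (not isolated), via ammonium methylide 9 (not isolated)
Conditions: Me3SiCH2OTf, CH2Cl2, 0 °C to rt; evaporate; CsF, DME, rt
Reagents that add atoms: (trimethylsilyl)methyl trifluoromethanesulfonate, C[Si](C)(C)COS(=O)(=O)C(F)(F)F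
Why: Me3SiCH2OTf quaternises the amine (expected mainly anti to the propenyl group) to salt 8, fluoride removes silicon to give the non-stabilised N-methylide 9, and its carbanion (future C2) adds suprafacially to the methyl-bearing alkene terminus (future C3) while the azepane N–C2 bond breaks in a concerted [2,3]-sigmatropic (Stevens-type) shift through a five-membered envelope transition state. The closest known reaction type is the fluoride-induced desilylation–[2,3] ring expansion of 2-vinylpyrrolidinium and 2-vinylpiperidinium (trimethylsilyl)methyl salts to eight- and nine-membered amines. The ten-membered ring is closed not end to end but by three-atom enlargement of the seven-membered ring (a five-centre, six-electron pericyclic closure fused to the azepane), so no high dilution is needed. The new C3 stereocentre is controlled by the azepane C2 stereocentre through 1,3-chirality transfer relayed by the (Z)-olefin: 1,3-allylic strain between the propenyl methyl group and the ring CH2 forces the C2–H bond to eclipse the alkene, nitrogen leaves and carbon arrives on the same single face, and the (S)-amine should give (S)-C3 together with the (E)-ring olefin. The step needs the [2,3] path to beat the [1,2]-shift, α′,β-elimination and alkylation at the chloropropyl chain, and the (E)-olefin transition state to beat the (Z) one; the first is secured by the very low barrier of the allylic shift of a non-stabilised ylide at room temperature (primary alkyl chlorides react far more slowly with carbanions), the second by the (Z)-propenyl group. Because the azepane is flexible, both N-epimers of 8 should reach this transition state and converge on 10.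

Step 6
Reactants: 10 (3S,4E)-1-(3-chloropropyl)-3-methyl-1,2,3,6,7,8,9,10-octahydroazecine
Product: 11 (S)-1-(3-chloropropyl)-3-methylazecane
Conditions: H2 (1 atm), PtO2, EtOAc, rt
Reagents that add atoms: none
Why: Heterogeneous catalytic hydrogenation of the strained (E)-cyclodecene; platinum is chosen over palladium because it causes little double-bond migration, so the allylic C3 stereocentre should not be scrambled, and the alkyl chloride is inert.

**Fragment B: the bis-quinolyl pyrrole**

Step 7
Reactants: 12 4-amino-2-methoxyphenol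
Product: 13 7-methoxyquinolin-6-ol
Conditions: glycerol, H2SO4, sodium 3-nitrobenzenesulfonate, 135 °C
Reagents that add atoms: glycerol, OCC(O)CO
Why: Skraup quinoline synthesis, in which the aniline adds to acrolein formed in situ, the ring closes at the unhindered position para to the methoxy group, and dehydration and oxidation give the 6,7-dioxygenated quinoline.

Step 8
Reactants: 13 7-methoxyquinolin-6-ol
Product: 14 5-bromo-7-methoxyquinolin-6-ol
Conditions: NBS, MeCN, 0 °C
Reagents that add atoms: N-bromosuccinimide, BrN1C(=O)CCC1=O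
Why: Electrophilic aromatic bromination directed by the free 6-hydroxyl to C5, the α-position ortho to OH (2-naphthol-type reactivity), which fixes a regiochemistry that 6,7-dimethoxyquinoline itself would not guarantee.

Step 9
Reactants: 14 5-bromo-7-methoxyquinolin-6-ol
Product: 15 5-bromo-6,7-dimethoxyquinoline
Conditions: MeI, K2CO3, DMF, rt
Reagents that add atoms: iodomethane, CI
Why: Williamson O-methylation of the phenoxide, which is far more nucleophilic than the quinoline nitrogen.

Step 10
Reactants: 15 5-bromo-6,7-dimethoxyquinoline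
Product: 16 6,7-dimethoxy-5-(4,4,5,5-tetramethyl-1,3,2-dioxaborolan-2-yl)quinoline
Conditions: B2pin2, PdCl2(dppf), KOAc, 1,4-dioxane, 90 °C
Reagents that add atoms: bis(pinacolato)diboron, CC1(C)OB(OC1(C)C)B1OC(C)(C)C(C)(C)O1
Why: Miyaura borylation (oxidative addition to zerovalent palladium, acetate-assisted transmetalation from B2pin2) should convert the hindered aryl bromide into the pinacol boronate.

Step 11
Reactants: 16 6,7-dimethoxy-5-(4,4,5,5-tetramethyl-1,3,2-dioxaborolan-2-yl)quinoline (2.5 equiv); 17 3,4-dibromo-1-(triisopropylsilyl)-1H-pyrrole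
Product: 19 3,4-bis(6,7-dimethoxyquinolin-5-yl)-1H-pyrrole, via N-silyl bis-quinolyl pyrrole 18 (not isolated)
Conditions: Pd(OAc)2, SPhos, K3PO4, toluene/H2O, 100 °C; then Bu4NF, THF, rt
Reagents that add atoms: none
Why: Twofold Suzuki–Miyaura coupling in which the bulky electron-rich SPhos ligand should let the ortho-methoxy boronate couple at both adjacent pyrrole positions while the N-silyl group masks the pyrrole nitrogen, after which fluoride cleaves the N–Si bond in the same flask.

**Union and end game**

Step 12
Reactants: 19 3,4-bis(6,7-dimethoxyquinolin-5-yl)-1H-pyrrole; 11 (S)-1-(3-chloropropyl)-3-methylazecane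
Product: 20 (S)-1-{3-[3,4-bis(6,7-dimethoxyquinolin-5-yl)-1H-pyrrol-1-yl]propyl}-3-methylazecane
Conditions: NaH, DMF, 0 °C; then 11, NaI (cat.), 60 °C
Reagents that add atoms: none
Why: SN2 N-alkylation of the sodium pyrrolide with iodide catalysis (possibly through the azetidinium ion, which opens to the same product); the anion is far more nucleophilic than the quinoline nitrogens.

Step 13
Reactants: 20 (S)-1-{3-[3,4-bis(6,7-dimethoxyquinolin-5-yl)-1H-pyrrol-1-yl]propyl}-3-methylazecane
Product: 21 target
Conditions: BBr3 (excess), CH2Cl2, −78 °C to rt; MeOH; work-up under argon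
Reagents that add atoms: none
Why: Lewis-acid aryl methyl ether cleavage, in which BBr3 coordinates each methoxy oxygen and bromide removes the methyl group by SN2; excess reagent compensates for complexation by the three basic nitrogens.

**Compound list**

1 | (S)-1-(tert-butoxycarbonyl)azepane-2-carboxylic acid | OC(=O)[C@@H]1CCCCCN1C(=O)OC(C)(C)C | starting material
2 | tert-butyl (S)-2-(1H-imidazole-1-carbonyl)azepane-1-carboxylate | O=C([C@@H]1CCCCCN1C(=O)OC(C)(C)C)n1ccnc1 | intermediate
3 | tert-butyl (S)-2-formylazepane-1-carboxylate | O=C[C@@H]1CCCCCN1C(=O)OC(C)(C)C | intermediate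
4 | tert-butyl (S)-2-[(Z)-prop-1-en-1-yl]azepane-1-carboxylate | C/C=C\[C@@H]1CCCCCN1C(=O)OC(C)(C)C | intermediate
5 | (S)-2-[(Z)-prop-1-en-1-yl]azepane hydrochloride | C/C=C\[C@@H]1CCCCCN1.Cl | intermediate
6 | 1-bromo-3-chloropropane | ClCCCBr | starting material
7 | (S)-1-(3-chloropropyl)-2-[(Z)-prop-1-en-1-yl]azepane | C/C=C\[C@@H]1CCCCCN1CCCCl | intermediate
8 | (2S)-1-(3-chloropropyl)-2-[(Z)-prop-1-en-1-yl]-1-[(trimethylsilyl)methyl]azepan-1-ium trifluoromethanesulfonate (N-epimers) | C/C=C\[C@@H]1CCCCC[N+]1(CCCCl)C[Si](C)(C)C.[O-]S(=O)(=O)C(F)(F)F | intermediate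
9 | [(2S)-1-(3-chloropropyl)-2-[(Z)-prop-1-en-1-yl]azepan-1-ium-1-yl]methanide | C/C=C\[C@@H]1CCCCC[N+]1(CCCCl)[CH2-] | intermediate
10 | (3S,4E)-1-(3-chloropropyl)-3-methyl-1,2,3,6,7,8,9,10-octahydroazecine | C[C@H]1/C=C/CCCCCN(CCCCl)C1 | intermediate
11 | (S)-1-(3-chloropropyl)-3-methylazecane | C[C@H]1CCCCCCCN(CCCCl)C1 | intermediate
12 | 4-amino-2-methoxyphenol | COc1cc(N)ccc1O | starting material
13 | 7-methoxyquinolin-6-ol | COc1cc2ncccc2cc1O | intermediate
14 | 5-bromo-7-methoxyquinolin-6-ol | COc1cc2ncccc2c(Br)c1O | intermediate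
15 | 5-bromo-6,7-dimethoxyquinoline | COc1cc2ncccc2c(Br)c1OC | intermediate
16 | 6,7-dimethoxy-5-(4,4,5,5-tetramethyl-1,3,2-dioxaborolan-2-yl)quinoline | COc1cc2ncccc2c(B2OC(C)(C)C(C)(C)O2)c1OC | intermediate
17 | 3,4-dibromo-1-(triisopropylsilyl)-1H-pyrrole | CC(C)[Si](C(C)C)(C(C)C)n1cc(Br)c(Br)c1 | starting material
18 | 3,4-bis(6,7-dimethoxyquinolin-5-yl)-1-(triisopropylsilyl)-1H-pyrrole | CC(C)[Si](C(C)C)(C(C)C)n1cc(-c2c(OC)c(OC)cc3ncccc23)c(-c2c(OC)c(OC)cc3ncccc23)c1 | intermediate
19 | 3,4-bis(6,7-dimethoxyquinolin-5-yl)-1H-pyrrole | c1c(-c2c(OC)c(OC)cc3ncccc23)c(-c2c(OC)c(OC)cc3ncccc23)c[nH]1 | intermediate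
20 | (S)-1-{3-[3,4-bis(6,7-dimethoxyquinolin-5-yl)-1H-pyrrol-1-yl]propyl}-3-methylazecane | C[C@H]1CCCCCCCN(CCCn2cc(-c3c(OC)c(OC)cc4ncccc34)c(-c3c(OC)c(OC)cc4ncccc34)c2)C1 | intermediate
21 | target | C[C@H]1CCCCCCCN(CCCn2cc(-c3c(O)c(O)cc4ncccc34)c(-c3c(O)c(O)cc4ncccc34)c2)C1 | target

**Step count**

Total: 13 steps. Longest linear sequence: 8 steps (steps 1–6, 12, 13).

**Steps most likely to fail**

Step 5 (key step). The short-lived non-stabilised ylide may be diverted before it rearranges: protonation by adventitious water, a [1,2]-shift, α′,β-elimination, or attack on the chloropropyl chain. Passage through the rotamer that leads to the (Z)-ring olefin would also erode the chirality transfer. The fallback uses an ester-stabilised ylide made under neutral conditions and removes the ester afterwards. It sets out from 7: tert-butyl diazoacetate with catalytic Cu(acac)2 in toluene at 85 °C should give, through the copper carbenoid, the N-ylide and the same [2,3]-shift, tert-butyl (3S,4E)-1-(3-chloropropyl)-3-methyl-1,2,3,6,7,8,9,10-octahydroazecine-2-carboxylate F1 as a mixture of C2 epimers. CF3CO2H in CH2Cl2 should cleave the ester to (3S,4E)-1-(3-chloropropyl)-3-methyl-1,2,3,6,7,8,9,10-octahydroazecine-2-carboxylic acid F2. Photoredox hydrodecarboxylation of this α-amino acid (9-mesityl-10-methylacridinium tetrafluoroborate, catalytic diphenyl disulfide, 2,6-lutidine, blue light) removes the carboxyl group and erases the C2 centre. The fallback comes back to the route at 10.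

Step 11. Transmetalation of the boronate, hindered by the ortho-methoxy group and the peri position, may be slow, so protodeboronation outruns coupling and the reaction stalls after one arylation. The fallback is a Negishi coupling, which avoids the boronate. It sets out from 15: bromine–lithium exchange (n-BuLi, THF, −78 °C) and transmetalation with ZnCl2 should give chloro(6,7-dimethoxyquinolin-5-yl)zinc F3. Coupling of excess F3 with 17 under Pd(OAc)2/SPhos in THF at 60 °C should give 18, and Bu4NF then removes the silyl group. The fallback comes back to the route at 19.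

Step 13. Fourfold demethylation may stay incomplete, the α-unsubstituted pyrrole may degrade under the Lewis acid and the HBr formed on quenching, and the catechols may oxidise in air on work-up. The fallback replaces the methyl ethers by benzyl ethers so that the last step is a neutral hydrogenolysis. It sets out from 14: BBr3 in CH2Cl2 on this simple bromide should give 5-bromoquinoline-6,7-diol F4, and BnBr/K2CO3 in DMF should give 6,7-bis(benzyloxy)-5-bromoquinoline F5. Miyaura borylation as in step 10 should give 6,7-bis(benzyloxy)-5-(4,4,5,5-tetramethyl-1,3,2-dioxaborolan-2-yl)quinoline F6. Twofold Suzuki coupling with 17 as in step 11 should give 3,4-bis[6,7-bis(benzyloxy)quinolin-5-yl]-1-(triisopropylsilyl)-1H-pyrrole F7, and Bu4NF should give 3,4-bis[6,7-bis(benzyloxy)quinolin-5-yl]-1H-pyrrole F8. Alkylation with 11 (NaH, DMF, NaI) should give (S)-1-(3-{3,4-bis[6,7-bis(benzyloxy)quinolin-5-yl]-1H-pyrrol-1-yl}propyl)-3-methylazecane F9. Hydrogenolysis (H2, Pd/C, THF/MeOH, AcOH) then removes the four benzyl groups, and the fallback comes back to the route at 21.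

Further compounds
F1 | step 5 | tert-butyl (3S,4E)-1-(3-chloropropyl)-3-methyl-1,2,3,6,7,8,9,10-octahydroazecine-2-carboxylate | C[C@H]1/C=C/CCCCCN(CCCCl)C1C(=O)OC(C)(C)C
F2 | step 5 | (3S,4E)-1-(3-chloropropyl)-3-methyl-1,2,3,6,7,8,9,10-octahydroazecine-2-carboxylic acid | C[C@H]1/C=C/CCCCCN(CCCCl)C1C(=O)O
F3 | step 11 | chloro(6,7-dimethoxyquinolin-5-yl)zinc | COc1cc2ncccc2c([Zn]Cl)c1OC
F4 | step 13 | 5-bromoquinoline-6,7-diol | Oc1cc2ncccc2c(Br)c1O
F5 | step 13 | 6,7-bis(benzyloxy)-5-bromoquinoline | Brc1c(OCc2ccccc2)c(OCc2ccccc2)cc2ncccc12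
F6 | step 13 | 6,7-bis(benzyloxy)-5-(4,4,5,5-tetramethyl-1,3,2-dioxaborolan-2-yl)quinoline | CC1(C)OB(OC1(C)C)c1c(OCc2ccccc2)c(OCc2ccccc2)cc2ncccc12
F7 | step 13 | 3,4-bis[6,7-bis(benzyloxy)quinolin-5-yl]-1-(triisopropylsilyl)-1H-pyrrole | CC(C)[Si](C(C)C)(C(C)C)n1cc(-c2c(OCc3ccccc3)c(OCc3ccccc3)cc3ncccc23)c(-c2c(OCc3ccccc3)c(OCc3ccccc3)cc3ncccc23)c1
F8 | step 13 | 3,4-bis[6,7-bis(benzyloxy)quinolin-5-yl]-1H-pyrrole | c1c(-c2c(OCc3ccccc3)c(OCc3ccccc3)cc3ncccc23)c(-c2c(OCc3ccccc3)c(OCc3ccccc3)cc3ncccc23)c[nH]1
F9 | step 13 | (S)-1-(3-{3,4-bis[6,7-bis(benzyloxy)quinolin-5-yl]-1H-pyrrol-1-yl}propyl)-3-methylazecane | C[C@H]1CCCCCCCN(CCCn2cc(-c3c(OCc5ccccc5)c(OCc5ccccc5)cc4ncccc34)c(-c3c(OCc5ccccc5)c(OCc5ccccc5)cc4ncccc34)c2)C1
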